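**Retrosynthetic overview**
1. The C2 hemiketal is unveiled last: the target comes from its 4‑methoxybenzyl (PMB) ketal by DDQ cleavage, which never breaks the C2–O bond.
2. The PMB ketal is cut at C2–C1' into two fragments of similar size, joined by a Pd‑catalysed asymmetric allylic alkylation that sets C2: a 2‑(PMB‑oxy)‑4‑methylbenzofuran‑3‑one (prochiral enolate) and (8R)‑8‑hydroxyfarnesyl acetate.
3. Ring fragment: the benzene ring is bought (ethyl 6‑methylsalicylate); the furanone ring, the only ring made, is closed first by a Dieckmann‑type intramolecular ester‑aldol condensation, then C2 is brominated and converted to the PMB acetal.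
4. Chain fragment: geranyl acetate → allylic oxidation at C8 → enal → Keck allylation (sets C8 as R) → cross‑metathesis to finish the prenyl end.

Assumption: the C2 hemiketal can epimerise by ring–chain tautomerism under basic conditions, so it is carried as a ketal ether to the last step and the free target is never exposed to base; the facial sense of step 10 is to be established on the first run.

**Step 1**
Reactants: 1 ethyl 2‑hydroxy‑6‑methylbenzoate; 2 ethyl bromoacetate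
Product: 3 ethyl 2‑(2‑ethoxy‑2‑oxoethoxy)‑6‑methylbenzoate
Conditions: K2CO3, DMF, 60 °C
Reagents that add atoms: none
Why: Williamson ether synthesis, in which the phenoxide formed by K2CO3 displaces bromide from the activated α‑bromo ester by SN2; no stereocentre is involved.

**Step 2**
Reactants: 3 ethyl 2‑(2‑ethoxy‑2‑oxoethoxy)‑6‑methylbenzoate
Product: 4 ethyl 3‑hydroxy‑4‑methyl‑1‑benzofuran‑2‑carboxylate (enol form of the β‑keto ester)
Conditions: NaOEt, toluene–EtOH, 80 °C; then 1 M HCl, 0 °C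
Reagents that add atoms: none
Why: Dieckmann‑type intramolecular ester‑aldol (Claisen) condensation, in which the aryloxyacetate enolate adds 5‑exo‑trig to the neighbouring benzoate carbonyl, ethoxide is lost, and deprotonation to the aromatic 3‑oxidobenzofuran drives closure of the furanone ring.

**Step 3**
Reactants: 4 ethyl 3‑hydroxy‑4‑methyl‑1‑benzofuran‑2‑carboxylate
Product: 5 4‑methyl‑1‑benzofuran‑3(2H)‑one
Conditions: 2 M HCl–AcOH (1:1), 100 °C, N2
Reagents that add atoms: none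
Why: Acid‑catalysed ester hydrolysis and decarboxylation of the β‑keto acid through its keto tautomer leaves the parent benzofuranone with a free C2 methylene.

**Step 4**
Reactants: 5 4‑methyl‑1‑benzofuran‑3(2H)‑one
Product: 6 2‑bromo‑4‑methyl‑1‑benzofuran‑3(2H)‑one (racemic)
Conditions: CuBr2 (2.1 equiv), EtOAc–CHCl3 (1:1), reflux; used at once
Reagents that add atoms: copper dibromide, Br[Cu]Br
Why: α‑Bromination of the aryl ketone through its enol with CuBr2, which halogenates the only enolisable position once and spares the acyl‑deactivated ring; the new C2 centre is racemic and is erased later.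

**Step 5**
Reactants: 6 2‑bromo‑4‑methyl‑1‑benzofuran‑3(2H)‑one; 7 4‑methoxybenzyl alcohol
Product: 8 2‑[(4‑methoxybenzyl)oxy]‑4‑methyl‑1‑benzofuran‑3(2H)‑one (racemic at C2)
Conditions: Ag2CO3, 4 Å MS, CH2Cl2, 0 °C → rt, dark
Reagents that add atoms: none
Why: Koenigs–Knorr‑type silver‑assisted alcoholysis of the α‑bromo ether (the reactivity of a ulosyl bromide) replaces bromide by the PMB alcohol to give a stable mixed acetal, still racemic at the enolisable C2.

**Step 6**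
Reactants: 9 geranyl acetate [(2E)‑3,7‑dimethylocta‑2,6‑dien‑1‑yl acetate]
Product: 10 (2E,6E)‑8‑hydroxy‑3,7‑dimethylocta‑2,6‑dien‑1‑yl acetate
Conditions: SeO2 (0.3 equiv), t‑BuOOH (3 equiv), salicylic acid (0.1 equiv), CH2Cl2, rt
Reagents that add atoms: selenium dioxide, O=[Se]=O (catalytic oxygen carrier); tert‑butyl hydroperoxide, CC(C)(C)OO (terminal oxygen source)
Why: Riley allylic oxidation in the catalytic Sharpless variant (ene reaction then [2,3]‑sigmatropic shift) attacks the E‑methyl group of the more electron‑rich remote trisubstituted alkene and gives the E‑allylic alcohol.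

**Step 7**
Reactants: 10 (2E,6E)‑8‑hydroxy‑3,7‑dimethylocta‑2,6‑dien‑1‑yl acetate
Product: 11 (2E,6E)‑3,7‑dimethyl‑8‑oxoocta‑2,6‑dien‑1‑yl acetate
Conditions: activated MnO2 (15 equiv), CH2Cl2, rt
Reagents that add atoms: none
Why: MnO2 oxidises only the allylic alcohol to the enal and leaves the acetate and both alkene geometries untouched.

**Step 8**
Reactants: 11 (2E,6E)‑3,7‑dimethyl‑8‑oxoocta‑2,6‑dien‑1‑yl acetate
Product: 12 (2E,6E,8R)‑8‑hydroxy‑3,7‑dimethylundeca‑2,6,10‑trien‑1‑yl acetate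
Conditions: allylSnBu3 (1.5 equiv), Ti(OiPr)4 (10 mol%), (R)‑BINOL (20 mol%), 4 Å MS, CH2Cl2, −20 °C, 72 h; aq. NaHCO3
Reagents that add atoms: allyltributylstannane, C=CC[Sn](CCCC)(CCCC)CCCC
Why: Keck asymmetric allylation, in which the (R)‑BINOL titanium Lewis acid binds the enal and directs 1,2‑addition of the allylstannane to the re face, setting C8 as R (the sense in which benzaldehyde gives the R alcohol with this catalyst).

**Step 9**
Reactants: 12 (2E,6E,8R)‑8‑hydroxy‑3,7‑dimethylundeca‑2,6,10‑trien‑1‑yl acetate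
Product: 13 (2E,6E,8R)‑8‑hydroxy‑3,7,11‑trimethyldodeca‑2,6,10‑trien‑1‑yl acetate
Conditions: second‑generation Grubbs catalyst (3 mol%), 2‑methyl‑2‑butene–CH2Cl2 (1:1), 35 °C
Reagents that add atoms: 2‑methyl‑2‑butene, CC=C(C)C
Why: Olefin cross‑metathesis, in which only the monosubstituted terminal alkene enters the ruthenium carbene cycle and exchanges its CH2 for the isopropylidene unit, while the trisubstituted alkenes and the C8 stereocentre are unaffected.

**Step 10**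
Reactants: 8 2‑[(4‑methoxybenzyl)oxy]‑4‑methyl‑1‑benzofuran‑3(2H)‑one; 13 (2E,6E,8R)‑8‑hydroxy‑3,7,11‑trimethyldodeca‑2,6,10‑trien‑1‑yl acetate
Product: 14 (2R)‑2‑[(2E,6E,8R)‑8‑hydroxy‑3,7,11‑trimethyldodeca‑2,6,10‑trien‑1‑yl]‑2‑[(4‑methoxybenzyl)oxy]‑4‑methyl‑1‑benzofuran‑3(2H)‑one
Conditions: Pd2(dba)3·CHCl3 (2.5 mol%), DACH‑phenyl Trost ligand (7.5 mol%; whichever enantiomer leads to the 2R product), Cs2CO3 (1.1 equiv), CH2Cl2, 0 °C → rt, argon
Reagents that add atoms: none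
Why: Tsuji–Trost asymmetric allylic alkylation, in which the soft aromatic cesium enolate of 8 attacks the less hindered CH2 end of the π‑allylpalladium formed from 13 (the E geometry is kept because syn–anti exchange would need σ‑bonding at the tertiary carbon) and the chiral ligand pocket selects the enolate face so that C2 forms as R.

**Step 11**
Reactants: 14 (2R)‑2‑[(2E,6E,8R)‑8‑hydroxy‑3,7,11‑trimethyldodeca‑2,6,10‑trien‑1‑yl]‑2‑[(4‑methoxybenzyl)oxy]‑4‑methyl‑1‑benzofuran‑3(2H)‑one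
Product: 15 (2R)‑2‑hydroxy‑2‑[(2E,6E,8R)‑8‑hydroxy‑3,7,11‑trimethyldodeca‑2,6,10‑trien‑1‑yl]‑4‑methyl‑1‑benzofuran‑3(2H)‑one (target)
Conditions: DDQ (1.3 equiv), CH2Cl2–H2O (20:1), 0 °C; work‑up without base (Celite, cold pH 5 buffer)
Reagents that add atoms: none
Why: Oxidative PMB ether cleavage, in which DDQ abstracts the benzylic hydride, water adds to the oxocarbenium ion and the hemiacetal collapses to 4‑methoxybenzaldehyde, so the C2–O bond is never broken and the R hemiketal is released with retention under non‑basic conditions.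

**Compound list**
1 | ethyl 2‑hydroxy‑6‑methylbenzoate | CCOC(=O)c1c(C)cccc1O | starting material
2 | ethyl bromoacetate | CCOC(=O)CBr | starting material
3 | ethyl 2‑(2‑ethoxy‑2‑oxoethoxy)‑6‑methylbenzoate | CCOC(=O)COc1cccc(C)c1C(=O)OCC | intermediate
4 | ethyl 3‑hydroxy‑4‑methyl‑1‑benzofuran‑2‑carboxylate | CCOC(=O)c1oc2cccc(C)c2c1O | intermediate
5 | 4‑methyl‑1‑benzofuran‑3(2H)‑one | Cc1cccc2OCC(=O)c12 | intermediate
6 | 2‑bromo‑4‑methyl‑1‑benzofuran‑3(2H)‑one (racemic) | Cc1cccc2OC(Br)C(=O)c12 | intermediate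
7 | 4‑methoxybenzyl alcohol | COc1ccc(CO)cc1 | starting material
8 | 2‑[(4‑methoxybenzyl)oxy]‑4‑methyl‑1‑benzofuran‑3(2H)‑one (racemic) | COc1ccc(COC2Oc3cccc(C)c3C2=O)cc1 | intermediate
9 | geranyl acetate | CC(C)=CCC/C(C)=C/COC(C)=O | starting material
10 | (2E,6E)‑8‑hydroxy‑3,7‑dimethylocta‑2,6‑dien‑1‑yl acetate | OC/C(C)=C/CC/C(C)=C/COC(C)=O | intermediate
11 | (2E,6E)‑3,7‑dimethyl‑8‑oxoocta‑2,6‑dien‑1‑yl acetate | O=C/C(C)=C/CC/C(C)=C/COC(C)=O | intermediate
12 | (2E,6E,8R)‑8‑hydroxy‑3,7‑dimethylundeca‑2,6,10‑trien‑1‑yl acetate | C=CC[C@@H](O)/C(C)=C/CC/C(C)=C/COC(C)=O | intermediate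
13 | (2E,6E,8R)‑8‑hydroxy‑3,7,11‑trimethyldodeca‑2,6,10‑trien‑1‑yl acetate | CC(C)=CC[C@@H](O)/C(C)=C/CC/C(C)=C/COC(C)=O | intermediate
14 | (2R)‑2‑[(2E,6E,8R)‑8‑hydroxy‑3,7,11‑trimethyldodeca‑2,6,10‑trien‑1‑yl]‑2‑[(4‑methoxybenzyl)oxy]‑4‑methyl‑1‑benzofuran‑3(2H)‑one | CC(C)=CC[C@@H](O)/C(C)=C/CC/C(C)=C/C[C@@]1(OCc3ccc(OC)cc3)Oc2cccc(C)c2C1=O | intermediate
15 | (2R)‑2‑hydroxy‑2‑[(2E,6E,8R)‑8‑hydroxy‑3,7,11‑trimethyldodeca‑2,6,10‑trien‑1‑yl]‑4‑methyl‑1‑benzofuran‑3(2H)‑one | CC(C)=CC[C@@H](O)/C(C)=C/CC/C(C)=C/C[C@@]1(O)Oc2cccc(C)c2C1=O | target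

**Totals**
Total step count: 11.
Longest linear sequence: 7 (steps 1–5, 10, 11). The chain branch is 6 (steps 6–9, 10, 11).

**Three steps most likely to fail**

Step 10. This nucleophile class is untested in asymmetric allylic alkylation, so linear/branched selectivity and the level of enantioselection at C2 are both open. The fallback replaces catalyst control by an auxiliary and a separation; it sets out from 6 (using 13) and comes back at 15. Bromide 6 is opened with (S)‑1‑(4‑methoxyphenyl)ethanol and Ag2CO3 to give 2‑[(1S)‑1‑(4‑methoxyphenyl)ethoxy]‑4‑methyl‑1‑benzofuran‑3(2H)‑one F1. Its cesium enolate is allylated with 13 under achiral Pd(PPh3)4, and the two C2 epimers, now diastereomers next to the auxiliary centre, are separated on silica. These are (2R)‑2‑[(2E,6E,8R)‑8‑hydroxy‑3,7,11‑trimethyldodeca‑2,6,10‑trien‑1‑yl]‑2‑[(1S)‑1‑(4‑methoxyphenyl)ethoxy]‑4‑methyl‑1‑benzofuran‑3(2H)‑one F2 and the discarded (2S)‑2‑[(2E,6E,8R)‑8‑hydroxy‑3,7,11‑trimethyldodeca‑2,6,10‑trien‑1‑yl]‑2‑[(1S)‑1‑(4‑methoxyphenyl)ethoxy]‑4‑methyl‑1‑benzofuran‑3(2H)‑one F3. DDQ on F2 removes the auxiliary as 4'‑methoxyacetophenone and gives 15.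

Step 11. DDQ may be slow on the electron‑poor ketal oxygen, may oxidise the C8 allylic alcohol, and any basic contact epimerises C2. The fallback uses a photolabile ketal; it sets out from 6 and comes back at 15. Alcoholysis of 6 with 2‑nitrobenzyl alcohol and Ag2CO3 gives 4‑methyl‑2‑[(2‑nitrobenzyl)oxy]‑1‑benzofuran‑3(2H)‑one F4. The asymmetric allylation of step 10 with 13 then gives (2R)‑2‑[(2E,6E,8R)‑8‑hydroxy‑3,7,11‑trimethyldodeca‑2,6,10‑trien‑1‑yl]‑4‑methyl‑2‑[(2‑nitrobenzyl)oxy]‑1‑benzofuran‑3(2H)‑one F5. Irradiation at 365 nm in MeCN at 0 °C releases 15 without any reagent.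

Step 5. Bromide 6 is labile (hydrolysis, self‑condensation) and the silver alcoholysis may give a poor yield. The fallback avoids the bromide by carbenoid O–H insertion; it sets out from 5 and comes back at 8. Diazo transfer with 4‑acetamidobenzenesulfonyl azide and DBU in MeCN gives 2‑diazo‑4‑methyl‑1‑benzofuran‑3(2H)‑one F6. Rh2(OAc)4‑catalysed O–H insertion into 7 in CH2Cl2 then gives 8.

**Further compounds**
F1 | step 10 | 2‑[(1S)‑1‑(4‑methoxyphenyl)ethoxy]‑4‑methyl‑1‑benzofuran‑3(2H)‑one | C[C@H](OC1Oc2cccc(C)c2C1=O)c1ccc(OC)cc1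
F2 | step 10 | (2R)‑2‑[(2E,6E,8R)‑8‑hydroxy‑3,7,11‑trimethyldodeca‑2,6,10‑trien‑1‑yl]‑2‑[(1S)‑1‑(4‑methoxyphenyl)ethoxy]‑4‑methyl‑1‑benzofuran‑3(2H)‑one | CC(C)=CC[C@@H](O)/C(C)=C/CC/C(C)=C/C[C@@]1(O[C@@H](C)c3ccc(OC)cc3)Oc2cccc(C)c2C1=O
F3 | step 10 | (2S)‑2‑[(2E,6E,8R)‑8‑hydroxy‑3,7,11‑trimethyldodeca‑2,6,10‑trien‑1‑yl]‑2‑[(1S)‑1‑(4‑methoxyphenyl)ethoxy]‑4‑methyl‑1‑benzofuran‑3(2H)‑one | CC(C)=CC[C@@H](O)/C(C)=C/CC/C(C)=C/C[C@]1(O[C@@H](C)c3ccc(OC)cc3)Oc2cccc(C)c2C1=O
F4 | step 11 | 4‑methyl‑2‑[(2‑nitrobenzyl)oxy]‑1‑benzofuran‑3(2H)‑one | Cc1cccc2OC(OCc3ccccc3[N+](=O)[O-])C(=O)c12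
F5 | step 11 | (2R)‑2‑[(2E,6E,8R)‑8‑hydroxy‑3,7,11‑trimethyldodeca‑2,6,10‑trien‑1‑yl]‑4‑methyl‑2‑[(2‑nitrobenzyl)oxy]‑1‑benzofuran‑3(2H)‑one | CC(C)=CC[C@@H](O)/C(C)=C/CC/C(C)=C/C[C@@]1(OCc3ccccc3[N+](=O)[O-])Oc2cccc(C)c2C1=O
F6 | step 5 | 2‑diazo‑4‑methyl‑1‑benzofuran‑3(2H)‑one | Cc1cccc2OC(=[N+]=[N-])C(=O)c12
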